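The eight-membered ring (C1–C8) has oxygen at C8, a methyl at C6 and the cyclopropane on C4–C5, which is the pattern of a cyclooct-4-enone (C8=O, C4=C5). It is disconnected at C6–C7 to a 2-methylene-6-[(E)-propenyl]tetrahydropyran (ring atoms O, C8, C1–C4) that is trans-fused to the C2/C3 γ-lactone and carries the silylated C13 side chain equatorially on C1. One thermal [3,3] shift enlarges the pyran to the carbocycle, forms C6–C7, sets the C6 methyl from the C4 carbinol centre and leaves a Z C4=C5 alkene for the cyclopropane. The pyran is built from an enantioenriched β-alkyl lactone by Michael addition, aldol addition and selenoetherification.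

Key step: step 9

Remarks on the chemistry:
- Atom labels: C1–C8 are the ring carbons of the final cyclooctane (C1 side chain, C8 hydroxyl, C7 CH2, C6 methyl, C4/C5 cyclopropane with C9 as its CH2). C10 is the lactone C=O on C3, C12 the lactone CH2 on C2, C13 the side-chain CH and C14 its CH2O. Ring A is the side-chain lactone (C8, C1, C13, C14); ring B is the C2/C3 γ-lactone.
- Assumption: 4-bromofuran-2(5H)-one (2) is purchased.
- Compounds 17 and 18 were checked through a chair array against the target: 4S in 17 leads to 6S in 18, the target configuration, so the pair needs no stereochemical correction.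
- Design points: C13 is set by catalytic asymmetric reduction and relayed C13 → C1 → C2 → C3/C4 → C6 → C8 → C4/C5. C8 is taken to the aldehyde level while ring B is masked as its enolate, so the enol ether comes from selenoetherification and elimination and no carbonyl methylenation has to tell two lactones apart. The cyclopropanation is hydroxyl-directed to spare the side-chain alkene.

Step 1
Reactants: 1 5-bromo-2-methylpent-2-ene; 2 4-bromofuran-2(5H)-one
Product: 4 4-(4-methylpent-3-en-1-yl)furan-2(5H)-one, via homoprenylzinc bromide 3 (not isolated)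
Conditions: Zn, LiCl, THF, 50 °C; then 2, PdCl2(dppf) (3 mol %), THF, 50 °C
Reagents that add atoms: none
Why: LiCl-assisted zinc insertion into the primary bromide and Negishi coupling at the vinylogous acyl bromide should give the β-alkyl butenolide without touching the trisubstituted alkene; no stereocentre is formed.

Step 2
Reactants: 4 4-(4-methylpent-3-en-1-yl)furan-2(5H)-one
Product: 5 (4S)-4-(4-methylpent-3-en-1-yl)oxolan-2-one
Conditions: Cu(OAc)2 (5 mol %), (R)-p-tol-BINAP (5.5 mol %), (MeO)2MeSiH, t-BuOH, toluene, 0 °C to rt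
Reagents that add atoms: none
Why: Copper hydride asymmetric conjugate reduction of a β-alkyl butenolide, in which the ligand-bound hydride adds to one face of C13; by the facial model for 3-alkylcyclopent-2-enones the (R)-ligand should give the (S)-lactone (the antipodal ligand is the remedy if the first run shows the opposite sense), and the isolated alkene and the lactone carbonyl are inert to the catalyst.

Step 3
Reactants: 5 (4S)-4-(4-methylpent-3-en-1-yl)oxolan-2-one; 6 furan-2(5H)-one
Product: 9 (4S)-4-[(3R,4S)-2-hydroxy-4-(4-methylpent-3-en-1-yl)oxolan-3-yl]oxolan-2-one (ring-A lactol; both anomers), via ring-A lithium enolate 7 (not isolated), via adduct enolate 8 (not isolated)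
Conditions: LiN(i-Pr)2, THF, −78 °C; 6 (0.95 equiv), −78 °C; i-Bu2AlH (1.2 equiv), −78 °C; aq. KNaC4H4O6
Reagents that add atoms: none
Why: Michael addition of a lactone enolate to a butenolide followed by hydride reduction of a lactone to a lactol: the enolate reacts anti to the C13 substituent (sets C1) through an open, synclinal transition state that keeps the furanone hydrogen in the crowded sector between C8 and C13 (sets C2), and because the adduct is still the lithium enolate of ring B when i-Bu2AlH is added, C10 is masked and only the C8 carbonyl is reduced (enolate protection, a tactic established for keto esters).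

Step 4
Reactants: 9 ring-A lactol
Product: 10 (4S)-4-[(3R,4S)-4-(hydroxymethyl)-8-methylnona-1,7-dien-3-yl]oxolan-2-one
Conditions: Ph3PCH3Br, KN(SiMe3)2, THF, 0 °C to rt
Reagents that add atoms: methyltriphenylphosphonium bromide, C[P+](c1ccccc1)(c1ccccc1)c1ccccc1.[Br-]
Why: Wittig methylenation of the lactol through its open hydroxy-aldehyde form turns C8 into a vinyl carbon and frees the C14 hydroxyl, the non-stabilised ylide being too weak a base to enolise ring B and fast enough at 0 °C to outrun epimerisation at C1.

Step 5
Reactants: 10 (4S)-4-[(3R,4S)-4-(hydroxymethyl)-8-methylnona-1,7-dien-3-yl]oxolan-2-one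
Product: 11 (4S)-4-[(3S,4S)-4-({[tert-butyl(dimethyl)silyl]oxy}methyl)-8-methylnona-1,7-dien-3-yl]oxolan-2-one
Conditions: TBSCl, imidazole, DMF, 0 °C to rt
Reagents that add atoms: tert-butyldimethylsilyl chloride, CC(C)(C)[Si](C)(C)Cl
Why: Standard silylation of the primary C14 alcohol, which must be masked before the next enolate is formed (the C1 descriptor changes only because silicon alters the priorities).

Step 6
Reactants: 11 silyl ether; 12 (E)-but-2-enal
Product: 14 (3S,4R)-4-[(3R,4S)-4-({[tert-butyl(dimethyl)silyl]oxy}methyl)-8-methylnona-1,7-dien-3-yl]-3-[(1S,2E)-1-hydroxybut-2-en-1-yl]oxolan-2-one, via lithium enolate 13 (not isolated)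
Conditions: LiN(i-Pr)2, THF, −78 °C; 12, −78 °C; AcOH, −78 °C
Reagents that add atoms: none
Why: Lithium aldol addition of the ring-B enolate (the only acidic site) to the enal in 1,2-fashion: the aldehyde approaches anti to the C2 substituent (trans-lactone, sets C3) and the ring-fixed (E)-enolate in a Zimmerman–Traxler chair should give the anti aldol (sets C4 as S).

Step 7
Reactants: 14 aldol adduct
Product: 15 (3aS,4S,6R,7R,7aR)-7-[(2S)-1-{[tert-butyl(dimethyl)silyl]oxy}-6-methylhept-5-en-2-yl]-6-[(phenylselanyl)methyl]-4-[(1E)-prop-1-en-1-yl]hexahydro-1H-furo[3,4-c]pyran-3-one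
Conditions: N-(phenylseleno)phthalimide, CSA (10 mol %), CH2Cl2, 0 °C to rt
Reagents that add atoms: N-(phenylseleno)phthalimide, O=C1c2ccccc2C(=O)N1[Se]c1ccccc1
Why: Selenoetherification (6-exo, Markovnikov) of the vinyl group by the C4 hydroxyl closes the pyran, seleniranium formation at the two other alkenes being reversible and without a productive internal nucleophile; the trans-fused lactone forces the chair with the propenyl group axial and the side chain equatorial, and the new C8 centre is lost in the next step.

Step 8
Reactants: 15 selenide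
Product: 17 (3aS,4S,7R,7aR)-7-[(2S)-1-{[tert-butyl(dimethyl)silyl]oxy}-6-methylhept-5-en-2-yl]-6-methylidene-4-[(1E)-prop-1-en-1-yl]hexahydro-1H-furo[3,4-c]pyran-3-one, via selenoxide 16 (not isolated)
Conditions: NaIO4, NaHCO3, MeOH/THF/H2O, 0 °C to rt; then i-Pr2NH, toluene, 100 °C (sealed tube); filtration through basic alumina
Reagents that add atoms: none
Why: Periodate oxidation of the selenide and thermal selenoxide syn-elimination, for which C8–H is the only β-hydrogen, so that the exocyclic enol ether is the only alkene that can form; NaIO4 does not attack the C=C bonds and the amine traps PhSeOH.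

Step 9
Reactants: 17 2-methylene-6-propenylpyran
Product: 18 (3aR,4R,7S,9aR,8Z)-4-[(2S)-1-{[tert-butyl(dimethyl)silyl]oxy}-6-methylhept-5-en-2-yl]-7-methyl-3,3a,4,6,7,9a-hexahydrocycloocta[c]furan-1,5-dione
Conditions: toluene (degassed), base-washed sealed tube, 175 °C
Reagents that add atoms: none
Why: Concerted, suprafacial [3,3]-sigmatropic (Claisen) rearrangement of the allyl vinyl ether C7=C8–O–C4–C5=C6; the closest known reaction type is the thermal ring expansion of 2-methylene-6-vinyltetrahydropyrans to cyclooct-4-enones. The eight-membered ring is not closed end to end but arises by two-carbon ring enlargement: C6–C7 forms across a chair-like six-centre array that shares C8, O and C4 with the pyran chair while O–C4 breaks. The one new stereocentre, C6, is controlled by the C4 carbinol centre (1,3-chirality transfer): with the (E)-propenyl group axial its methyl lies pseudo-equatorial in the array, and bonding of C7 to the alkene face that this array presents should give 6S. The step needs chair over boat geometry and a precursor that keeps its exocyclic double bond; the trans-fused lactone locks the pyran chair with propenyl axial and side chain equatorial so that no ring flip is required, the E alkene keeps the methyl out of the ring, and neutral conditions free of acid and base prevent double-bond migration and C3 epimerisation. The ring forces the new C4=C5 alkene to be Z and the carbonyl appears at C8.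

Step 10
Reactants: 18 cyclooct-4-enone
Product: 19 (3aR,4R,5S,7S,9aR,8Z)-4-[(2S)-1-{[tert-butyl(dimethyl)silyl]oxy}-6-methylhept-5-en-2-yl]-5-hydroxy-7-methyl-3a,4,5,6,7,9a-hexahydrocycloocta[c]furan-1(3H)-one
Conditions: LiBH(s-Bu)3, THF, −78 °C; H2O
Reagents that add atoms: none
Why: Hydride reduction of the ketone by a bulky borohydride, which should approach C8 from the ring periphery on the face of the C1 hydrogen, away from the branched side chain, to give the alcohol cis to that chain (8S); the lactone is inert at −78 °C.

Step 11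
Reactants: 19 C8 alcohol
Product: 20 C4–C5 cyclopropane of 19 with C9 syn to the C8 hydroxyl (1R,2R,3R,4R,5R,6S,8S,13S by the atom labels)
Conditions: Et2Zn, CH2I2, CH2Cl2, −10 to 0 °C
Reagents that add atoms: diiodomethane, ICI
Why: Hydroxyl-directed Simmons–Smith cyclopropanation (Et2Zn/CH2I2): the C8 zinc alkoxide carries the carbenoid across the ring to the C4=C5 face syn to oxygen, which is also the face anti to the C6 methyl (sets C4 and C5), and this internal delivery should make the ring alkene react ahead of the undirected side-chain alkene.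

Step 12
Reactants: 20 cyclopropyl alcohol
Product: 21 C8 triethylsilyl ether of 20
Conditions: Et3SiOTf, 2,6-lutidine, CH2Cl2, −78 °C
Reagents that add atoms: triethylsilyl trifluoromethanesulfonate, CC[Si](CC)(CC)OS(=O)(=O)C(F)(F)F
Why: Silylation of the hindered secondary alcohol with a silyl triflate, needed so that the C8 oxygen does not consume base or selenenyl halide in the next step.

Step 13
Reactants: 21 bis-silyl ether lactone
Product: 23 C3-phenylselanyl lactone with selenium cis to H-2, via lithium enolate 22 (not isolated)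
Conditions: LiN(i-Pr)2, THF, −78 °C; PhSeBr, −78 °C
Reagents that add atoms: benzeneselenenyl bromide, Br[Se]c1ccccc1
Why: α-Selenenylation of the lactone lithium enolate (C3–H is the only acidic site once C8 is a silyl ether), selenium entering anti to the C1–C2 bond and hence cis to H-2, as the later syn-elimination requires.

Step 14
Reactants: 23 C3-phenylselanyl lactone
Product: 25 C2=C3 butenolide bis-silyl ether (1R,4R,5R,6S,8S,13S), via selenoxide 24 (not isolated)
Conditions: NaIO4, NaHCO3, THF/MeOH/H2O, rt
Reagents that add atoms: none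
Why: Selenide oxidation and selenoxide syn-elimination towards C2–H at room temperature should give the butenolide, elimination towards the cyclopropane C4–H being ruled out by strain, and periodate spares the trisubstituted alkene.

Step 15
Reactants: 25 butenolide bis-silyl ether
Product: 26 diol with C14–OH and C8–OH free
Conditions: HF·pyridine, pyridine, THF, 0 °C to rt
Reagents that add atoms: none
Why: Fluoride cleavage of both silyl ethers under buffered, non-basic conditions that should leave the butenolide, the cyclopropane and the alkene untouched.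

Step 16
Reactants: 26 diol
Product: 27 target, the C14 acetate with free C8 hydroxyl (CNP0267808.2)
Conditions: AcCl (1.05 equiv), 2,4,6-collidine, CH2Cl2, −78 °C
Reagents that add atoms: acetyl chloride, CC(Cl)=O
Why: Chemoselective acylation of the primary C14 alcohol in the presence of the hindered secondary C8 alcohol with one equivalent of acetyl chloride and a hindered pyridine base at low temperature.

Compound list
1 | 5-bromo-2-methylpent-2-ene | CC(C)=CCCBr | starting material
2 | 4-bromofuran-2(5H)-one | O=C1C=C(Br)CO1 | starting material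
3 | (4-methylpent-3-en-1-yl)zinc bromide | CC(C)=CCC[Zn]Br | intermediate (not isolated)
4 | 4-(4-methylpent-3-en-1-yl)furan-2(5H)-one | CC(C)=CCCC1=CC(=O)OC1 | intermediate
5 | (4S)-4-(4-methylpent-3-en-1-yl)oxolan-2-one (ring A) | O=C1C[C@H](CCC=C(C)C)CO1 | intermediate
6 | furan-2(5H)-one | O=C1OCC=C1 | starting material
7 | lithium enolate of 5 | [Li]OC1=C[C@H](CCC=C(C)C)CO1 | intermediate (not isolated)
8 | ring-B lithium enolate of the Michael adduct | O=C1OC[C@@H](CCC=C(C)C)[C@@H]1[C@H]1COC(O[Li])=C1 | intermediate (not isolated)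
9 | (4S)-4-[(3R,4S)-2-hydroxy-4-(4-methylpent-3-en-1-yl)oxolan-3-yl]oxolan-2-one, both anomers | OC1OC[C@@H](CCC=C(C)C)[C@@H]1[C@H]1COC(=O)C1 | intermediate
10 | (4S)-4-[(3R,4S)-4-(hydroxymethyl)-8-methylnona-1,7-dien-3-yl]oxolan-2-one | OC[C@@H](CCC=C(C)C)[C@@H](C=C)[C@H]1COC(=O)C1 | intermediate
11 | (4S)-4-[(3S,4S)-4-({[tert-butyl(dimethyl)silyl]oxy}methyl)-8-methylnona-1,7-dien-3-yl]oxolan-2-one | CC(C)(C)[Si](C)(C)OC[C@@H](CCC=C(C)C)[C@@H](C=C)[C@H]1COC(=O)C1 | intermediate
12 | (E)-but-2-enal (crotonaldehyde) | C/C=C/C=O | starting material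
13 | lithium enolate of 11 | CC(C)(C)[Si](C)(C)OC[C@@H](CCC=C(C)C)[C@@H](C=C)[C@H]1COC(O[Li])=C1 | intermediate (not isolated)
14 | (3S,4R)-4-[(3R,4S)-4-({[tert-butyl(dimethyl)silyl]oxy}methyl)-8-methylnona-1,7-dien-3-yl]-3-[(1S,2E)-1-hydroxybut-2-en-1-yl]oxolan-2-one | CC(C)(C)[Si](C)(C)OC[C@@H](CCC=C(C)C)[C@@H](C=C)[C@H]1COC(=O)[C@@H]1[C@@H](O)/C=C/C | intermediate
15 | trans-lactone-fused 2-[(phenylselanyl)methyl]-6-[(E)-propenyl]pyran (3aS,4S,6R,7R,7aR; C8 drawn with CH2SePh equatorial, its epimer serves equally) | CC(C)(C)[Si](C)(C)OC[C@@H](CCC=C(C)C)[C@@H]1[C@H]2COC(=O)[C@@H]2[C@H](/C=C/C)O[C@H]1C[Se]c1ccccc1 | intermediate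
16 | selenoxide of 15 (both configurations at selenium) | CC(C)(C)[Si](C)(C)OC[C@@H](CCC=C(C)C)[C@@H]1[C@H]2COC(=O)[C@@H]2[C@H](/C=C/C)O[C@H]1C[Se](=O)c1ccccc1 | intermediate (not isolated)
17 | trans-lactone-fused 2-methylene-6-[(E)-propenyl]tetrahydropyran (3aS,4S,7R,7aR; side chain 2S), the precursor of the key step | CC(C)(C)[Si](C)(C)OC[C@@H](CCC=C(C)C)[C@@H]1[C@H]2COC(=O)[C@@H]2[C@H](/C=C/C)OC1=C | intermediate
18 | lactone-fused (Z)-cyclooct-4-enone (3aR,4R,7S,9aR; side chain 2S), the product of the key step | CC(C)(C)[Si](C)(C)OC[C@@H](CCC=C(C)C)[C@@H]1[C@H]2COC(=O)[C@@H]2/C=C\[C@@H](C)CC1=O | intermediate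
19 | (8S)-alcohol of 18 (3aR,4R,5S,7S,9aR) | CC(C)(C)[Si](C)(C)OC[C@@H](CCC=C(C)C)[C@@H]1[C@H]2COC(=O)[C@@H]2/C=C\[C@@H](C)C[C@@H]1O | intermediate
20 | cyclopropyl alcohol (1R,2R,3R,4R,5R,6S,8S,13S) | CC(C)(C)[Si](C)(C)OC[C@@H](CCC=C(C)C)[C@@H]1[C@H]2COC(=O)[C@@H]2[C@@H]2C[C@@H]2[C@@H](C)C[C@@H]1O | intermediate
21 | C8 triethylsilyl ether of 20 | CC(C)(C)[Si](C)(C)OC[C@@H](CCC=C(C)C)[C@@H]1[C@H]2COC(=O)[C@@H]2[C@@H]2C[C@@H]2[C@@H](C)C[C@@H]1O[Si](CC)(CC)CC | intermediate
22 | lithium enolate of 21 | CC(C)(C)[Si](C)(C)OC[C@@H](CCC=C(C)C)[C@@H]1[C@H]2COC(O[Li])=C2[C@@H]2C[C@@H]2[C@@H](C)C[C@@H]1O[Si](CC)(CC)CC | intermediate (not isolated)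
23 | C3-phenylselanyl lactone, selenium cis to H-2 | CC(C)(C)[Si](C)(C)OC[C@@H](CCC=C(C)C)[C@@H]1[C@H]2COC(=O)[C@@]2([Se]c2ccccc2)[C@@H]2C[C@@H]2[C@@H](C)C[C@@H]1O[Si](CC)(CC)CC | intermediate
24 | selenoxide of 23 | CC(C)(C)[Si](C)(C)OC[C@@H](CCC=C(C)C)[C@@H]1[C@H]2COC(=O)[C@@]2([Se](=O)c2ccccc2)[C@@H]2C[C@@H]2[C@@H](C)C[C@@H]1O[Si](CC)(CC)CC | intermediate (not isolated)
25 | butenolide with C14–OTBS and C8–OTES (1R,4R,5R,6S,8S,13S) | CC(C)(C)[Si](C)(C)OC[C@@H](CCC=C(C)C)[C@@H]1C2=C(C(=O)OC2)[C@@H]2C[C@@H]2[C@@H](C)C[C@@H]1O[Si](CC)(CC)CC | intermediate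
26 | diol (C14–OH, C8–OH) | OC[C@@H](CCC=C(C)C)[C@@H]1C2=C(C(=O)OC2)[C@@H]2C[C@@H]2[C@@H](C)C[C@@H]1O | intermediate
27 | CNP0267808.2, C14 acetate with free C8–OH (1R,4R,5R,6S,8S,13S) | CC(=O)OC[C@@H](CCC=C(C)C)[C@@H]1C2=C(C(=O)OC2)[C@@H]2C[C@@H]2[C@@H](C)C[C@@H]1O | target

Total step count: 16. Longest linear sequence: 16 steps (1 → 27).

Steps most likely to fail

1. Step 9 (key step). What may go wrong: acid-catalysed migration of the exocyclic double bond into the ring before the shift, epimerisation at C3 that unlocks the pyran chair, or leakage through a boat-like array that erodes the C6 configuration. The fallback sets out from 17 and comes back at 19, or at 18 through F1. Instead of thermolysis, 17 is treated with i-Bu3Al in CH2Cl2 from −78 °C to room temperature. This organoaluminium-promoted Claisen ring expansion runs far below the temperature at which the enol ether isomerises, and the aluminium-bound C8 ketone is reduced in the same flask by β-hydride transfer, which should give 19 directly. Should hydride arrive on the other face, the product is the (8R)-alcohol F1, which Dess–Martin periodinane oxidises to 18 for step 10.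

2. Step 3. What may go wrong: incomplete facial pairing of enolate and furanone (C2 epimers that cannot be corrected later), and loss of chemoselectivity in the hydride stage if the ring-B enolate is protonated or equilibrates before i-Bu2AlH arrives. The fallback sets out from 5 and comes back at 11; it uses an aldehyde-level donor under auxiliary control, so no second lactone has to be spared. Lactone 5 is reduced with i-Bu2AlH to the ring-A lactol F2, which is condensed with (R)-1-amino-2-(methoxymethyl)pyrrolidine to the hydroxy hydrazone F3 and silylated (TBSCl, imidazole) to the silyl ether F4. Deprotonation with LiN(i-Pr)2 gives the lithium azaenolate F5, whose Michael addition to 6 sets C1 by the auxiliary and gives, after protonation, the Michael adduct F6. Aqueous oxalic acid cleaves the hydrazone to the aldehyde F7, and Wittig methylenation (Ph3PCH3Br, KN(SiMe3)2) gives 11.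

3. Step 11. What may go wrong: competitive cyclopropanation of the electron-rich side-chain alkene if transannular delivery from the C8 alkoxide is weak, and with it poor facial control. The fallback sets out from 19 and comes back at 20; it installs a closer directing group. i-Bu2AlH reduces ring B of 19 to the ring-B lactol F8, whose C10 hydroxyl is homoallylic to C4=C5 and lies on the required face. Et2Zn/CH2I2 then gives the cyclopropyl lactol F9, and Ag2CO3 on Celite oxidises the lactol back to the lactone, giving 20.

Further compounds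
F1 | step 9 | (8R)-alcohol, C8 epimer of 19 | CC(C)(C)[Si](C)(C)OC[C@@H](CCC=C(C)C)[C@@H]1[C@H]2COC(=O)[C@@H]2/C=C\[C@@H](C)C[C@H]1O
F2 | step 3 | (4S)-4-(4-methylpent-3-en-1-yl)oxolan-2-ol (ring-A lactol, both anomers) | OC1C[C@H](CCC=C(C)C)CO1
F3 | step 3 | hydroxy hydrazone of the open lactol with (R)-1-amino-2-(methoxymethyl)pyrrolidine | OC[C@@H](CCC=C(C)C)C/C=N/N1CCC[C@@H]1COC
F4 | step 3 | tert-butyldimethylsilyl ether of F3 | CC(C)(C)[Si](C)(C)OC[C@@H](CCC=C(C)C)C/C=N/N1CCC[C@@H]1COC
F5 | step 3 | lithium azaenolate of F4 | CC(C)(C)[Si](C)(C)OC[C@@H](CCC=C(C)C)/C=C/N([Li])N1CCC[C@@H]1COC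
F6 | step 3 | Michael adduct of F5 with 6 (hydrazone, ring B attached at C1) | CC(C)(C)[Si](C)(C)OC[C@@H](CCC=C(C)C)[C@@H](/C=N/N1CCC[C@@H]1COC)[C@H]1COC(=O)C1
F7 | step 3 | C8 aldehyde from hydrolysis of F6 | CC(C)(C)[Si](C)(C)OC[C@@H](CCC=C(C)C)[C@@H](C=O)[C@H]1COC(=O)C1
F8 | step 11 | ring-B lactol of 19 (both anomers at C10) | CC(C)(C)[Si](C)(C)OC[C@@H](CCC=C(C)C)[C@@H]1[C@H]2COC(O)[C@@H]2/C=C\[C@@H](C)C[C@@H]1O
F9 | step 11 | cyclopropyl lactol from F8 | CC(C)(C)[Si](C)(C)OC[C@@H](CCC=C(C)C)[C@@H]1[C@H]2COC(O)[C@@H]2[C@@H]2C[C@@H]2[C@@H](C)C[C@@H]1O
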